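**Plan**

- Ring C shares the O1–C8a and C4–C4a bonds with ring A, so O1, C8a, C4a and C4 can be written as an ortho-quinone methide heterodiene. The retrosynthesis lowers the C4 ketone to a 4-methoxy ether and cuts O1–C2 and C3–C4, giving a ring A salicylaldehyde and an (E)-enol acetate that carries ring B on C2 and the oxygen on C3.
- The salicylaldehyde is cut at the formyl C–C bond and at the benzylic C–H of the side chain, back to a 1,1-diarylethene, which is cut at the aryl–C bond into 2,4,6-trihydroxyacetophenone and a 4-benzyloxyphenyl Grignard reagent.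
- Forward: ring A is built first (side chain, then formyl group), ring C is closed onto it in one (4+2) step that also brings in ring B, and the route ends with adjustment of C4 to the ketone and hydrogenolysis of four benzyl ethers.
- Stereochemistry: the side-chain centre comes from iridium-catalysed asymmetric hydrogenation; C3 from the chiral phosphate in the cycloaddition; C2 from trans closure relative to C3; C4 is transient.

Key step: step 9

Assumption: the sense of induction of the chiral catalysts in steps 4 and 9 cannot be assigned on paper, so the antipode written in step 4 is provisional, and in both steps the enantiomer that gives the stated configuration is meant.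

**Route**

Step 1
Reactants: 1 2,4,6-trihydroxyacetophenone
Product: 2 1-[2,6-dihydroxy-4-(methoxymethoxy)phenyl]ethanone
Conditions: MOMCl (1.05 equiv), iPr2NEt (1.2 equiv), THF, 0 °C
Reagents that add atoms: chloromethyl methyl ether, COCCl
Why: Williamson-type O-alkylation (MOM protection) should occur at the 4-hydroxyl, the most acidic one and the only one not hydrogen-bonded to the acetyl carbonyl.

Step 2
Reactants: 2 1-[2,6-dihydroxy-4-(methoxymethoxy)phenyl]ethanone
Product: 3 1-[2,6-bis(benzyloxy)-4-(methoxymethoxy)phenyl]ethanone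
Conditions: BnBr (2.5 equiv), K2CO3 (3 equiv), DMF, 70 °C
Reagents that add atoms: benzyl bromide, BrCc1ccccc1
Why: Williamson etherification in hot DMF overcomes the chelated hydrogen bonds and benzylates both remaining hydroxyls, as in the perbenzylation of phloroacetophenone, while the MOM ether is inert to base.

Step 3
Reactants: 3 1-[2,6-bis(benzyloxy)-4-(methoxymethoxy)phenyl]ethanone; 4 1-(benzyloxy)-4-bromobenzene
Product: 7 1,3-bis(benzyloxy)-2-{1-[4-(benzyloxy)phenyl]ethenyl}-5-(methoxymethoxy)benzene, via [4-(benzyloxy)phenyl]magnesium bromide 5 (not isolated), via tertiary carbinol 6 (not isolated)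
Conditions: 4, Mg, THF, reflux; then 3, LaCl3·2LiCl (1 equiv), THF, 0 °C → rt; NH4Cl aq; then p-toluenesulfonic acid monohydrate (2 mol %), toluene, 40 °C
Reagents that add atoms: none
Why: Grignard addition to the hindered ketone, with LaCl3·2LiCl to suppress enolisation, gives a doubly benzylic tertiary carbinol that loses water by E1 dehydration to the only possible alkene.

Step 4
Reactants: 7 1,3-bis(benzyloxy)-2-{1-[4-(benzyloxy)phenyl]ethenyl}-5-(methoxymethoxy)benzene
Product: 8 1,3-bis(benzyloxy)-2-{(1R)-1-[4-(benzyloxy)phenyl]ethyl}-5-(methoxymethoxy)benzene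
Conditions: H2 (30 bar), [Ir(cod)(L)]BArF (2 mol %; cod = 1,5-cyclooctadiene, L = (S)-4-tert-butyl-2-[2-(diphenylphosphanyl)phenyl]-4,5-dihydro-1,3-oxazole, BArF = tetrakis[3,5-bis(trifluoromethyl)phenyl]borate), CH2Cl2, rt
Reagents that add atoms: none
Why: Iridium-catalysed asymmetric hydrogenation of a 1,1-diarylethene should set the (R) centre, because the ortho,ortho-disubstituted ring is twisted out of the alkene plane and the para-substituted ring is coplanar, so the P,N-ligated catalyst sees two very different aryl groups; the alkene cannot isomerise and the benzyl ethers are not cleaved by the homogeneous catalyst.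

Step 5
Reactants: 8 1,3-bis(benzyloxy)-2-{(1R)-1-[4-(benzyloxy)phenyl]ethyl}-5-(methoxymethoxy)benzene
Product: 9 3,5-bis(benzyloxy)-4-{(1R)-1-[4-(benzyloxy)phenyl]ethyl}phenol
Conditions: HCl (1.25 M in MeOH), THF, 40 °C
Reagents that add atoms: none
Why: Acid-catalysed acetal exchange with methanol (MOM cleavage) frees the phenol, while aryl benzyl ethers and the benzylic C–H centre are inert to dilute acid.

Step 6
Reactants: 9 3,5-bis(benzyloxy)-4-{(1R)-1-[4-(benzyloxy)phenyl]ethyl}phenol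
Product: 10 4,6-bis(benzyloxy)-5-{(1R)-1-[4-(benzyloxy)phenyl]ethyl}-2-hydroxybenzaldehyde
Conditions: MgCl2 (2 equiv), Et3N (4 equiv), (CH2O)n (6 equiv), THF, reflux
Reagents that add atoms: paraformaldehyde (formaldehyde), C=O
Why: Magnesium-mediated ortho-formylation (Casnati–Skattebøl): the magnesium phenoxide delivers formaldehyde to the ortho carbon and a second formaldehyde oxidises the benzylic alkoxide by hydride transfer; the two ortho positions are equivalent and the para position is blocked.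

Step 7
Reactants: 11 2-[4-(benzyloxy)phenyl]ethanol
Product: 12 [4-(benzyloxy)phenyl]acetaldehyde
Conditions: PhI(OAc)2 (1.1 equiv), (2,2,6,6-tetramethylpiperidin-1-yl)oxyl (TEMPO, 10 mol %), CH2Cl2, rt
Reagents that add atoms: none
Why: Oxoammonium-mediated (TEMPO/PhI(OAc)2) alcohol oxidation stops at the aldehyde and is mild enough for an enolisable arylacetaldehyde, which is used without storage.

Step 8
Reactants: 12 [4-(benzyloxy)phenyl]acetaldehyde
Product: 13 (E)-2-[4-(benzyloxy)phenyl]ethenyl acetate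
Conditions: Ac2O (4 equiv), KOAc (0.5 equiv), 120 °C; crystallisation
Reagents that add atoms: acetic anhydride, CC(=O)OC(C)=O
Why: Enol ester formation: acetate-mediated enolisation and O-acylation by the anhydride give the styryl acetate, in which the conjugated, less hindered (E) isomer is expected to predominate and to be obtained pure by crystallisation.

Step 9
Reactants: 10 4,6-bis(benzyloxy)-5-{(1R)-1-[4-(benzyloxy)phenyl]ethyl}-2-hydroxybenzaldehyde; 13 (E)-2-[4-(benzyloxy)phenyl]ethenyl acetate (2 equiv)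
Product: 16 (2R,3S,4R)-5,7-bis(benzyloxy)-2-[4-(benzyloxy)phenyl]-6-{(1R)-1-[4-(benzyloxy)phenyl]ethyl}-4-methoxy-3,4-dihydro-2H-chromen-3-yl acetate (the C4 epimer serves equally), via dimethyl acetal 14 (not isolated), via ortho-quinone methide 15 (not isolated)
Conditions: HC(OMe)3 (2 equiv), the appropriate enantiomer of 3,3′-bis(2,4,6-triisopropylphenyl)-1,1′-binaphthyl-2,2′-diyl hydrogen phosphate (10 mol %), 5 Å MS, CH2Cl2, 0 °C → rt
Reagents that add atoms: trimethyl orthoformate, COC(OC)OC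
Why: Proposed new method: acid and orthoformate should turn aldehyde 10 into acetal 14, which loses methanol to give the 4-methoxy ortho-quinone methide 15 as a hydrogen-bonded ion pair with the chiral phosphate (an ortho-hydroxybenzyl oxocarbenium ion); the acetoxy-bearing carbon of 13 then bonds to C4 and the phenolic oxygen closes on C2. The closest known reactions are the acid-catalysed three-component synthesis of 4-alkoxy-2-arylchromans from salicylaldehydes, orthoformates and styrenes and the chiral phosphoric acid-catalysed (4+2) cycloadditions of ortho-quinone methides with electron-rich alkenes, while an enol ester as the two-carbon partner and enantiocontrol in the three-component form are not yet shown. Ring C closes as a six-membered ring in an asynchronous inverse-demand hetero-Diels–Alder mode, C3–C4 first and O1–C2 second, endo with respect to the former alkene carbons. C3 (together with the transient C4) is set by which face of the enol acetate the phosphate-bound quinone methide accepts, and C2 ends trans to C3 either by suprafacial addition to the (E)-alkene or, if the benzylic cation is long-lived, by anti opening of the acetoxonium ion formed with the neighbouring acetate, so both pathways lead to the diequatorial 2,3-trans ring. The step needs regioselectivity, secured because the 4-benzyloxyphenyl group stabilises charge at C2 far better than the acyl-damped enol oxygen could at C3, and face selectivity at C3, which rests on the catalyst because the side-chain centre is remote. Since that centre is already fixed, a wrong-face adduct is a diastereomer that can be removed by chromatography or crystallisation, and the C4 configuration does not matter because the centre is oxidised later.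

Step 10
Reactants: 16 (2R,3S,4R)-5,7-bis(benzyloxy)-2-[4-(benzyloxy)phenyl]-6-{(1R)-1-[4-(benzyloxy)phenyl]ethyl}-4-methoxy-3,4-dihydro-2H-chromen-3-yl acetate
Product: 17 (2R,3S,4R)-5,7-bis(benzyloxy)-2-[4-(benzyloxy)phenyl]-6-{(1R)-1-[4-(benzyloxy)phenyl]ethyl}-4-methoxy-3,4-dihydro-2H-chromen-3-ol
Conditions: K2CO3 (0.2 equiv), MeOH/THF (2:1), rt
Reagents that add atoms: none
Why: Base-catalysed transesterification (Zemplén-type methanolysis) removes the acetate, and the benzylic methyl ether, the benzyl ethers and all stereocentres are inert to carbonate.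

Step 11
Reactants: 17 (2R,3S,4R)-5,7-bis(benzyloxy)-2-[4-(benzyloxy)phenyl]-6-{(1R)-1-[4-(benzyloxy)phenyl]ethyl}-4-methoxy-3,4-dihydro-2H-chromen-3-ol
Product: 18 (2R,3S)-5,7-bis(benzyloxy)-2-[4-(benzyloxy)phenyl]-6-{(1R)-1-[4-(benzyloxy)phenyl]ethyl}-3,4-dihydro-2H-chromene-3,4-diol (mixture of C4 epimers)
Conditions: p-toluenesulfonic acid monohydrate (5 mol %), THF/H2O (4:1), 0.02 M, rt
Reagents that add atoms: water, O
Why: SN1 solvolysis: the methoxy group sits on a 2,4,6-trioxygenated benzylic carbon, ionises under mild acid and the cation is captured by the large excess of water, with high dilution holding back attack by C8 of a second molecule; C2 and C3 are untouched.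

Step 12
Reactants: 18 (2R,3S)-5,7-bis(benzyloxy)-2-[4-(benzyloxy)phenyl]-6-{(1R)-1-[4-(benzyloxy)phenyl]ethyl}-3,4-dihydro-2H-chromene-3,4-diol
Product: 19 (2R,3R)-5,7-bis(benzyloxy)-2-[4-(benzyloxy)phenyl]-6-{(1R)-1-[4-(benzyloxy)phenyl]ethyl}-3-hydroxy-2,3-dihydro-4H-chromen-4-one
Conditions: activated MnO2 (15 equiv), CH2Cl2, rt
Reagents that add atoms: none
Why: Benzylic alcohol oxidation with activated MnO2 should take only the electron-rich benzylic C4 hydroxyl and leave the unactivated C3 hydroxyl, so both C4 epimers converge on the trans 3-hydroxy ketone.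

Step 13
Reactants: 19 (2R,3R)-5,7-bis(benzyloxy)-2-[4-(benzyloxy)phenyl]-6-{(1R)-1-[4-(benzyloxy)phenyl]ethyl}-3-hydroxy-2,3-dihydro-4H-chromen-4-one
Product: 20 (2R,3R)-3,5,7-trihydroxy-2-(4-hydroxyphenyl)-6-[(1R)-1-(4-hydroxyphenyl)ethyl]-2,3-dihydro-4H-chromen-4-one
Conditions: H2 (1 atm), 10% Pd/C, EtOAc/MeOH (1:1), rt
Reagents that add atoms: none
Why: Catalytic hydrogenolysis cleaves the four aryl benzyl ethers under neutral conditions, which leave the hydrogen-bonded aryl ketone, the diarylethane C–C bonds and the three stereocentres unchanged.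

**Compound list**

1 | 2,4,6-trihydroxyacetophenone | CC(=O)c1c(O)cc(O)cc1O | starting material
2 | 1-[2,6-dihydroxy-4-(methoxymethoxy)phenyl]ethanone | CC(=O)c1c(O)cc(OCOC)cc1O | intermediate
3 | 1-[2,6-bis(benzyloxy)-4-(methoxymethoxy)phenyl]ethanone | CC(=O)c1c(OCc2ccccc2)cc(OCOC)cc1OCc3ccccc3 | intermediate
4 | 1-(benzyloxy)-4-bromobenzene | Brc1ccc(OCc2ccccc2)cc1 | starting material
5 | [4-(benzyloxy)phenyl]magnesium bromide (not isolated) | Br[Mg]c1ccc(OCc2ccccc2)cc1 | intermediate
6 | racemic 1-[2,6-bis(benzyloxy)-4-(methoxymethoxy)phenyl]-1-[4-(benzyloxy)phenyl]ethanol (not isolated) | CC(O)(c1ccc(OCc2ccccc2)cc1)c3c(OCc4ccccc4)cc(OCOC)cc3OCc5ccccc5 | intermediate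
7 | 1,3-bis(benzyloxy)-2-{1-[4-(benzyloxy)phenyl]ethenyl}-5-(methoxymethoxy)benzene | C=C(c1ccc(OCc2ccccc2)cc1)c3c(OCc4ccccc4)cc(OCOC)cc3OCc5ccccc5 | intermediate
8 | 1,3-bis(benzyloxy)-2-{(1R)-1-[4-(benzyloxy)phenyl]ethyl}-5-(methoxymethoxy)benzene | C[C@H](c1ccc(OCc2ccccc2)cc1)c3c(OCc4ccccc4)cc(OCOC)cc3OCc5ccccc5 | intermediate
9 | 3,5-bis(benzyloxy)-4-{(1R)-1-[4-(benzyloxy)phenyl]ethyl}phenol | C[C@H](c1ccc(OCc2ccccc2)cc1)c3c(OCc4ccccc4)cc(O)cc3OCc5ccccc5 | intermediate
10 | 4,6-bis(benzyloxy)-5-{(1R)-1-[4-(benzyloxy)phenyl]ethyl}-2-hydroxybenzaldehyde | C[C@H](c1ccc(OCc2ccccc2)cc1)c3c(OCc4ccccc4)cc(O)c(C=O)c3OCc5ccccc5 | intermediate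
11 | 2-[4-(benzyloxy)phenyl]ethanol | OCCc1ccc(OCc2ccccc2)cc1 | starting material
12 | [4-(benzyloxy)phenyl]acetaldehyde | O=CCc1ccc(OCc2ccccc2)cc1 | intermediate
13 | (E)-2-[4-(benzyloxy)phenyl]ethenyl acetate | CC(=O)O/C=C/c1ccc(OCc2ccccc2)cc1 | intermediate
14 | 3,5-bis(benzyloxy)-4-{(1R)-1-[4-(benzyloxy)phenyl]ethyl}-2-(dimethoxymethyl)phenol (not isolated) | C[C@H](c1ccc(OCc2ccccc2)cc1)c3c(OCc4ccccc4)cc(O)c(C(OC)OC)c3OCc5ccccc5 | intermediate
15 | 3,5-bis(benzyloxy)-4-{(1R)-1-[4-(benzyloxy)phenyl]ethyl}-6-(methoxymethylidene)cyclohexa-2,4-dien-1-one (not isolated) | C[C@H](c1ccc(OCc2ccccc2)cc1)C3=C(OCc4ccccc4)C(=COC)C(=O)C=C3OCc5ccccc5 | intermediate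
16 | (2R,3S,4R)-5,7-bis(benzyloxy)-2-[4-(benzyloxy)phenyl]-6-{(1R)-1-[4-(benzyloxy)phenyl]ethyl}-4-methoxy-3,4-dihydro-2H-chromen-3-yl acetate | C[C@H](c1ccc(OCc2ccccc2)cc1)c3c(OCc4ccccc4)cc5c(c3OCc6ccccc6)[C@@H](OC)[C@H](OC(C)=O)[C@@H](c7ccc(OCc8ccccc8)cc7)O5 | intermediate
17 | (2R,3S,4R)-5,7-bis(benzyloxy)-2-[4-(benzyloxy)phenyl]-6-{(1R)-1-[4-(benzyloxy)phenyl]ethyl}-4-methoxy-3,4-dihydro-2H-chromen-3-ol | C[C@H](c1ccc(OCc2ccccc2)cc1)c3c(OCc4ccccc4)cc5c(c3OCc6ccccc6)[C@@H](OC)[C@H](O)[C@@H](c7ccc(OCc8ccccc8)cc7)O5 | intermediate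
18 | (2R,3S)-5,7-bis(benzyloxy)-2-[4-(benzyloxy)phenyl]-6-{(1R)-1-[4-(benzyloxy)phenyl]ethyl}-3,4-dihydro-2H-chromene-3,4-diol, C4 epimers | C[C@H](c1ccc(OCc2ccccc2)cc1)c3c(OCc4ccccc4)cc5c(c3OCc6ccccc6)C(O)[C@H](O)[C@@H](c7ccc(OCc8ccccc8)cc7)O5 | intermediate
19 | (2R,3R)-5,7-bis(benzyloxy)-2-[4-(benzyloxy)phenyl]-6-{(1R)-1-[4-(benzyloxy)phenyl]ethyl}-3-hydroxy-2,3-dihydro-4H-chromen-4-one | C[C@H](c1ccc(OCc2ccccc2)cc1)c3c(OCc4ccccc4)cc5c(c3OCc6ccccc6)C(=O)[C@H](O)[C@@H](c7ccc(OCc8ccccc8)cc7)O5 | intermediate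
20 | (2R,3R)-3,5,7-trihydroxy-2-(4-hydroxyphenyl)-6-[(1R)-1-(4-hydroxyphenyl)ethyl]-2,3-dihydro-4H-chromen-4-one | C[C@H](c1ccc(O)cc1)c1c(O)cc2c(c1O)C(=O)[C@H](O)[C@@H](c1ccc(O)cc1)O2 | target

**Step count and risks**

Total step count: 13. Longest linear sequence: 11 steps (steps 1–6 and 9–13); steps 7 and 8 form the second branch.

Step 9 (key step). The enol acetate may react too slowly with the strongly stabilised oxocarbenium ion, or face selection at C3 by the phosphate may be poor. The fallback is the chalcone epoxide route to trans-dihydroflavonols; it sets out from phenol 9 and comes back at ketone 19, so steps 9 to 12 are bypassed. Friedel–Crafts C-acetylation of 9 (Ac2O, BF3·OEt2, 0 °C) should give 1-[4,6-bis(benzyloxy)-5-{(1R)-1-[4-(benzyloxy)phenyl]ethyl}-2-hydroxyphenyl]ethanone F1. MOM protection (MOMCl, NaH, DMF) then gives 1-[4,6-bis(benzyloxy)-5-{(1R)-1-[4-(benzyloxy)phenyl]ethyl}-2-(methoxymethoxy)phenyl]ethanone F2. Claisen–Schmidt condensation with 4-(benzyloxy)benzaldehyde (KOH, EtOH/THF) gives (2E)-1-[4,6-bis(benzyloxy)-5-{(1R)-1-[4-(benzyloxy)phenyl]ethyl}-2-(methoxymethoxy)phenyl]-3-[4-(benzyloxy)phenyl]prop-2-en-1-one F3. Julia–Colonna epoxidation (poly-L-leucine or its antipode, urea–H2O2, 1,8-diazabicyclo[5.4.0]undec-7-ene, THF) gives [4,6-bis(benzyloxy)-5-{(1R)-1-[4-(benzyloxy)phenyl]ethyl}-2-(methoxymethoxy)phenyl]{(2R,3S)-3-[4-(benzyloxy)phenyl]oxiran-2-yl}methanone F4. HCl in MeOH/THF then removes the MOM group and lets the freed phenol open the epoxide at the benzylic carbon with inversion (6-endo), which should give 19.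

Step 4. The catalyst may not distinguish the two aryl groups well enough, or reduction of the hindered alkene may stall. The fallback replaces asymmetric catalysis by resolution; it sets out from alkene 7 and comes back at 8. Hydrogenation with the achiral complex [Ir(cod)(PCy3)(py)]PF6 (H2, CH2Cl2), which spares benzyl ethers, should give racemic 1,3-bis(benzyloxy)-2-{1-[4-(benzyloxy)phenyl]ethyl}-5-(methoxymethoxy)benzene F5. Preparative chromatography on a chiral stationary phase (supercritical CO2/alcohol) then separates 8 from 1,3-bis(benzyloxy)-2-{(1S)-1-[4-(benzyloxy)phenyl]ethyl}-5-(methoxymethoxy)benzene F6, which is discarded.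

Step 12. MnO2 may cleave the 3,4-glycol or over-oxidise the product to the flavonol. The fallback oxidises C4 while the C3 oxygen is still acetylated; it sets out from 16 and comes back at 19. Mild aqueous acid (as in step 11) applied to 16 should give (2R,3S)-5,7-bis(benzyloxy)-2-[4-(benzyloxy)phenyl]-6-{(1R)-1-[4-(benzyloxy)phenyl]ethyl}-4-hydroxy-3,4-dihydro-2H-chromen-3-yl acetate F7 as C4 epimers. Dess–Martin periodinane (1,1,1-triacetoxy-1,1-dihydro-1,2-benziodoxol-3(1H)-one, NaHCO3, CH2Cl2) then gives (2R,3R)-5,7-bis(benzyloxy)-2-[4-(benzyloxy)phenyl]-6-{(1R)-1-[4-(benzyloxy)phenyl]ethyl}-4-oxo-3,4-dihydro-2H-chromen-3-yl acetate F8. Acid-catalysed methanolysis (HCl from AcCl in MeOH, 0 °C) frees the 3-hydroxyl without base, which could open ring C, and should give 19.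

Further compounds
F1 | step 9 | 1-[4,6-bis(benzyloxy)-5-{(1R)-1-[4-(benzyloxy)phenyl]ethyl}-2-hydroxyphenyl]ethanone | C[C@H](c1ccc(OCc2ccccc2)cc1)c3c(OCc4ccccc4)cc(O)c(C(C)=O)c3OCc5ccccc5
F2 | step 9 | 1-[4,6-bis(benzyloxy)-5-{(1R)-1-[4-(benzyloxy)phenyl]ethyl}-2-(methoxymethoxy)phenyl]ethanone | C[C@H](c1ccc(OCc2ccccc2)cc1)c3c(OCc4ccccc4)cc(OCOC)c(C(C)=O)c3OCc5ccccc5
F3 | step 9 | (2E)-1-[4,6-bis(benzyloxy)-5-{(1R)-1-[4-(benzyloxy)phenyl]ethyl}-2-(methoxymethoxy)phenyl]-3-[4-(benzyloxy)phenyl]prop-2-en-1-one | C[C@H](c1ccc(OCc2ccccc2)cc1)c3c(OCc4ccccc4)cc(OCOC)c(C(=O)/C=C/c6ccc(OCc7ccccc7)cc6)c3OCc5ccccc5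
F4 | step 9 | [4,6-bis(benzyloxy)-5-{(1R)-1-[4-(benzyloxy)phenyl]ethyl}-2-(methoxymethoxy)phenyl]{(2R,3S)-3-[4-(benzyloxy)phenyl]oxiran-2-yl}methanone | C[C@H](c1ccc(OCc2ccccc2)cc1)c3c(OCc4ccccc4)cc(OCOC)c(C(=O)[C@@H]6O[C@H]6c7ccc(OCc8ccccc8)cc7)c3OCc5ccccc5
F5 | step 4 | racemic 1,3-bis(benzyloxy)-2-{1-[4-(benzyloxy)phenyl]ethyl}-5-(methoxymethoxy)benzene | CC(c1ccc(OCc2ccccc2)cc1)c3c(OCc4ccccc4)cc(OCOC)cc3OCc5ccccc5
F6 | step 4 | 1,3-bis(benzyloxy)-2-{(1S)-1-[4-(benzyloxy)phenyl]ethyl}-5-(methoxymethoxy)benzene | C[C@@H](c1ccc(OCc2ccccc2)cc1)c3c(OCc4ccccc4)cc(OCOC)cc3OCc5ccccc5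
F7 | step 12 | (2R,3S)-5,7-bis(benzyloxy)-2-[4-(benzyloxy)phenyl]-6-{(1R)-1-[4-(benzyloxy)phenyl]ethyl}-4-hydroxy-3,4-dihydro-2H-chromen-3-yl acetate, C4 epimers | C[C@H](c1ccc(OCc2ccccc2)cc1)c3c(OCc4ccccc4)cc5c(c3OCc6ccccc6)C(O)[C@H](OC(C)=O)[C@@H](c7ccc(OCc8ccccc8)cc7)O5
F8 | step 12 | (2R,3R)-5,7-bis(benzyloxy)-2-[4-(benzyloxy)phenyl]-6-{(1R)-1-[4-(benzyloxy)phenyl]ethyl}-4-oxo-3,4-dihydro-2H-chromen-3-yl acetate | C[C@H](c1ccc(OCc2ccccc2)cc1)c3c(OCc4ccccc4)cc5c(c3OCc6ccccc6)C(=O)[C@H](OC(C)=O)[C@@H](c7ccc(OCc8ccccc8)cc7)O5
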